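**Retrosynthetic overview**
- Kushenol U is reached by fluoride cleavage of a 4′-O-silyl ether. TBS replaces an acetal-type group so that no acid meets the C7 phenol next to the lavandulyl alkenes.
- The strategy rests on ring A: OMe on C5, H on C6, OH on C7 and the lavandulyl CH2 on C8. C5–C8 map onto C1–C4 of a 1,1-dimethoxy-3-silyloxy diene with the lavandulyl CH2 on C4. C4a and C8a are the C5=C6 alkene of a preformed (2S)-2-aryl-2,3-dihydro-4H-pyran-4-one (ring C). The disconnections are C4a–C5 and C8–C8a.
- The dienophile carries a phenylsulfinyl group on C4a. It activates the vinylogous ester and, lying cis to H8a in the adduct, leaves by thermal syn-elimination. A sulfonyl group on the quaternary C4a would have no such exit, because H8a is neither acidic nor anti. Loss of methanol then aromatises ring A.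
- Pyranone: asymmetric hetero-Diels–Alder reaction (sets C2), sulfenylation, S-oxidation. Diene: (S)-limonene (source of C2″) by ring cleavage, Wittig olefination, haloform reaction, acylation of 1,1-dimethoxyethene and enol silylation.
- Ring order: ring B is bought with the aldehyde, ring C is made first, ring A last.

Key step: step 11

Assumption: the titanium catalyst made from (S)-BINOL is taken to direct the diene to the Si face of the aldehyde, as (2S) requires; if the sense proves opposite, (R)-BINOL is used in step 2.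

**Route**

Step 1
Reactants: 1 4-hydroxybenzaldehyde
Product: 2 4-(tert-butyldimethylsilyloxy)benzaldehyde
Conditions: TBSCl, imidazole, DMF, rt
Reagents that add atoms: tert-butyldimethylsilyl chloride, CC(C)(C)[Si](C)(C)Cl
Why: Imidazole-mediated O-silylation of a phenol; the aryl silyl ether should survive the Lewis acid, sulfenylation, peracid and thermal steps and is later removed by fluoride without acid.

Step 2
Reactants: 2 4-(tert-butyldimethylsilyloxy)benzaldehyde, 3 (E)-1-methoxy-3-(trimethylsilyloxy)buta-1,3-diene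
Product: 5 (2S)-2-[4-(tert-butyldimethylsilyloxy)phenyl]-2,3-dihydro-4H-pyran-4-one, via aldol adduct 4 (not isolated)
Conditions: (S)-BINOL (20 mol%), Ti(OiPr)4 (10 mol%), 4 Å MS, Et2O, −20 °C; then CF3CO2H (cat.), CH2Cl2, 0 °C
Reagents that add atoms: none
Why: Catalytic asymmetric hetero-Diels–Alder reaction of the Mukaiyama-aldol type, in which the chiral titanium binaphtholate directs the diene terminus to the Si face of the aldehyde and so sets C2 as S, after which acid closes the ring by oxa-Michael addition with loss of methanol.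

Step 3
Reactants: 5 (2S)-2-[4-(tert-butyldimethylsilyloxy)phenyl]-2,3-dihydro-4H-pyran-4-one
Product: 6 (2S)-2-[4-(tert-butyldimethylsilyloxy)phenyl]-5-(phenylsulfanyl)-2,3-dihydro-4H-pyran-4-one
Conditions: PhSCl, pyridine, CH2Cl2, −78 → 0 °C
Reagents that add atoms: benzenesulfenyl chloride, ClSc1ccccc1
Why: Electrophilic α-sulfenylation of a vinylogous ester, in which the enol-ether carbon C5 of the pyranone attacks sulfur, the cation at C6 is stabilised by the ring oxygen and pyridine removes the C5 proton, leaving C2 untouched.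

Step 4
Reactants: 6 (2S)-2-[4-(tert-butyldimethylsilyloxy)phenyl]-5-(phenylsulfanyl)-2,3-dihydro-4H-pyran-4-one
Product: 7 (2S)-2-[4-(tert-butyldimethylsilyloxy)phenyl]-5-(phenylsulfinyl)-2,3-dihydro-4H-pyran-4-one (both sulfur epimers)
Conditions: mCPBA (1.0 equiv), CH2Cl2, −78 → −40 °C
Reagents that add atoms: 3-chloroperoxybenzoic acid, O=C(OO)c1cccc(Cl)c1
Why: Chemoselective sulfide-to-sulfoxide oxidation with one equivalent of peracid at low temperature; the electron-poor C=C should not be epoxidised, and the sulfur epimers need no separation because sulfur is expelled in step 11.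

Step 5
Reactants: 8 (S)-limonene
Product: 9 (4S)-1-methyl-4-(prop-1-en-2-yl)-7-oxabicyclo[4.1.0]heptane (limonene 1,2-oxide, both epoxide diastereomers)
Conditions: mCPBA (1.0 equiv), CH2Cl2, 0 °C
Reagents that add atoms: 3-chloroperoxybenzoic acid, O=C(OO)c1cccc(Cl)c1
Why: Prilezhaev epoxidation, selective for the trisubstituted ring alkene over the 1,1-disubstituted isopropenyl alkene; the diastereomers converge in step 6 and C4 is untouched.

Step 6
Reactants: 9 (4S)-limonene 1,2-oxide
Product: 11 (3S)-6-oxo-3-(prop-1-en-2-yl)heptanal, via diol 10 (not isolated)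
Conditions: H5IO6, THF/H2O, 0 °C → rt
Reagents that add atoms: water, O
Why: Acid-assisted epoxide hydrolysis followed by Malaprade glycol cleavage opens the ring between C1 and C2 to a methyl ketone and an aldehyde, and the stereocentre, β to the aldehyde, cannot epimerise.

Step 7
Reactants: 11 (3S)-6-oxo-3-(prop-1-en-2-yl)heptanal
Product: 12 (5S)-8-methyl-5-(prop-1-en-2-yl)non-7-en-2-one
Conditions: iPrPPh3I, n-BuLi, THF, 0 °C; then 11, −78 → 0 °C
Reagents that add atoms: isopropyltriphenylphosphonium iodide, CC(C)[P+](c1ccccc1)(c1ccccc1)c1ccccc1.[I-]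
Why: Wittig olefination with one equivalent of the unstabilised isopropylidene ylide should react at the aldehyde much faster than at the methyl ketone and builds the prenyl terminus, which has no E/Z issue.

Step 8
Reactants: 12 (5S)-8-methyl-5-(prop-1-en-2-yl)non-7-en-2-one
Product: 14 (4S)-7-methyl-4-(prop-1-en-2-yl)oct-6-enoic acid, via tribromomethyl ketone 13 (not isolated)
Conditions: Br2, NaOH, dioxane/H2O, 0 °C; then Na2SO3; aq. HCl to pH 3, 0 °C
Reagents that add atoms: sodium hydroxide, [Na+].[OH-]
Why: Haloform reaction, in which exhaustive enolate bromination of the methyl group and hydroxide cleavage give the acid with one carbon less; in cold, strongly alkaline hypobromite the isolated alkenes should react more slowly than the ketone enolate, and sulfite removes excess oxidant before acidification.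

Step 9
Reactants: 14 (4S)-7-methyl-4-(prop-1-en-2-yl)oct-6-enoic acid, 15 1,1-dimethoxyethene
Product: 17 (6S)-1,1-dimethoxy-9-methyl-6-(prop-1-en-2-yl)deca-1,8-dien-3-one, via acid chloride 16 (not isolated)
Conditions: (COCl)2, DMF (cat.), CH2Cl2, 0 °C → rt; then 15 (2 equiv), Et3N, Et2O, 0 °C → rt
Reagents that add atoms: none
Why: C-acylation of a ketene acetal by an acid chloride, in which the nucleophilic CH2 of 15 attacks the acyl chloride and the dimethoxycarbenium ion loses a proton to the amine to give the β,β-dimethoxy enone.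

Step 10
Reactants: 17 (6S)-1,1-dimethoxy-9-methyl-6-(prop-1-en-2-yl)deca-1,8-dien-3-one
Product: 18 {[(3Z,6R)-1,1-dimethoxy-9-methyl-6-(prop-1-en-2-yl)deca-1,3,8-trien-3-yl]oxy}trimethylsilane
Conditions: LDA, THF, −78 °C; TMSCl, −78 → 0 °C; non-aqueous work-up, used crude
Reagents that add atoms: chlorotrimethylsilane, C[Si](C)(C)Cl
Why: Kinetic deprotonation at the only enolisable position and O-silylation give the 1,1-dimethoxy-3-silyloxy diene; the Z enolate expected for an alkyl alkenyl ketone places the lavandulyl CH2 on the outside of the s-cis diene (the descriptor changes from S to R only through CIP priorities).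

Step 11
Reactants: 7 (2S)-2-[4-(tert-butyldimethylsilyloxy)phenyl]-5-(phenylsulfinyl)-2,3-dihydro-4H-pyran-4-one, 18 the (3Z,6R)-1,1-dimethoxy-3-silyloxy diene
Product: 22 (2S)-2-[4-(tert-butyldimethylsilyloxy)phenyl]-7-hydroxy-5-methoxy-8-[(2R)-5-methyl-2-(prop-1-en-2-yl)hex-4-en-1-yl]chroman-4-one, via cycloadduct 19 (not isolated), via ketal 20 (not isolated), via aryl silyl ether 21 (not isolated)
Conditions: 18 (2.5 equiv), toluene, rt → 80 °C; then 10% aq. citric acid, THF, rt
Reagents that add atoms: none
Why: Normal-demand Diels–Alder reaction in which the silyl-enol-ether terminus C4 of 18 (future C8) bonds to C8a, the β-carbon of the sulfinyl enone, and the ketene-acetal carbon C1 (future C5) bonds to C4a; this asynchronous intermolecular [4+2] cycloaddition closes ring A as a six-membered carbocycle. In adduct 19 the sulfinyl group on C4a and H on C8a are cis, so thermal syn-elimination of PhSOH restores C4a=C8a; 1,4-loss of methanol from the doubly allylic ketal 20 (H from C8, OMe from C5) then aromatises ring A, and mild acid frees the C7 phenol from its TMS ether. The closest known reaction types are the Diels–Alder reaction with sulfenic acid elimination of 3-sulfinylchromones, where the sulfinyl enone acts as an alkyne equivalent, and the aromatising cycloadditions of 1,1-dialkoxy-3-silyloxy dienes with alkynes and haloquinones. No stereocentre is created: the sp3 centres C4a, C8 and C8a of 19 are transient, the C2–O1 bond is never broken under these neutral conditions, and C2″ is remote. The step needs regioselectivity, which is secured by pairing the most nucleophilic diene terminus with the doubly activated C8a, so that OMe, OH and the lavandulyl CH2 arrive on C5, C7 and C8 without any selective O-alkylation.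

Step 12
Reactants: 22 (2S)-2-[4-(tert-butyldimethylsilyloxy)phenyl]-7-hydroxy-5-methoxy-8-[(2R)-5-methyl-2-(prop-1-en-2-yl)hex-4-en-1-yl]chroman-4-one
Product: 23 kushenol U, (2S)-7-hydroxy-2-(4-hydroxyphenyl)-5-methoxy-8-[(2R)-5-methyl-2-(prop-1-en-2-yl)hex-4-en-1-yl]chroman-4-one
Conditions: Bu4NF, AcOH (1:1), THF, 0 °C
Reagents that add atoms: none
Why: Fluoride-induced cleavage of the aryl silyl ether; the acetic acid buffer should keep the flavanone from opening to the chalcone (which would racemise C2), and no acid strong enough to cyclise the C7 phenol onto the lavandulyl alkenes is present.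

**Compound list**

1 | 4-hydroxybenzaldehyde | O=Cc1ccc(O)cc1 | starting material
2 | 4-(tert-butyldimethylsilyloxy)benzaldehyde | O=Cc1ccc(O[Si](C)(C)C(C)(C)C)cc1 | intermediate
3 | (E)-1-methoxy-3-(trimethylsilyloxy)buta-1,3-diene | CO/C=C/C(=C)O[Si](C)(C)C | starting material
4 | (1E,5S)-5-[4-(tert-butyldimethylsilyloxy)phenyl]-1-methoxy-5-(trimethylsilyloxy)pent-1-en-3-one | CO/C=C/C(=O)C[C@H](O[Si](C)(C)C)c1ccc(O[Si](C)(C)C(C)(C)C)cc1 | intermediate (not isolated)
5 | (2S)-2-[4-(tert-butyldimethylsilyloxy)phenyl]-2,3-dihydro-4H-pyran-4-one | O=C1C=CO[C@H](c2ccc(O[Si](C)(C)C(C)(C)C)cc2)C1 | intermediate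
6 | (2S)-2-[4-(tert-butyldimethylsilyloxy)phenyl]-5-(phenylsulfanyl)-2,3-dihydro-4H-pyran-4-one | O=C1C(Sc2ccccc2)=CO[C@H](c2ccc(O[Si](C)(C)C(C)(C)C)cc2)C1 | intermediate
7 | (2S)-2-[4-(tert-butyldimethylsilyloxy)phenyl]-5-(phenylsulfinyl)-2,3-dihydro-4H-pyran-4-one, both sulfur epimers | O=C1C(S(=O)c2ccccc2)=CO[C@H](c2ccc(O[Si](C)(C)C(C)(C)C)cc2)C1 | intermediate
8 | (S)-limonene, (4S)-1-methyl-4-(prop-1-en-2-yl)cyclohex-1-ene | CC1=CC[C@H](CC1)C(C)=C | starting material
9 | (4S)-1-methyl-4-(prop-1-en-2-yl)-7-oxabicyclo[4.1.0]heptane, both epoxide diastereomers | CC12OC1C[C@H](CC2)C(C)=C | intermediate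
10 | (4S)-1-methyl-4-(prop-1-en-2-yl)cyclohexane-1,2-diol | OC1C[C@H](CCC1(C)O)C(C)=C | intermediate (not isolated)
11 | (3S)-6-oxo-3-(prop-1-en-2-yl)heptanal | O=CC[C@H](CCC(C)=O)C(C)=C | intermediate
12 | (5S)-8-methyl-5-(prop-1-en-2-yl)non-7-en-2-one | CC(C)=CC[C@H](CCC(C)=O)C(C)=C | intermediate
13 | (5S)-1,1,1-tribromo-8-methyl-5-(prop-1-en-2-yl)non-7-en-2-one | CC(C)=CC[C@H](CCC(=O)C(Br)(Br)Br)C(C)=C | intermediate (not isolated)
14 | (4S)-7-methyl-4-(prop-1-en-2-yl)oct-6-enoic acid | CC(C)=CC[C@H](CCC(=O)O)C(C)=C | intermediate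
15 | 1,1-dimethoxyethene | C=C(OC)OC | starting material
16 | (4S)-7-methyl-4-(prop-1-en-2-yl)oct-6-enoyl chloride | CC(C)=CC[C@H](CCC(=O)Cl)C(C)=C | intermediate (not isolated)
17 | (6S)-1,1-dimethoxy-9-methyl-6-(prop-1-en-2-yl)deca-1,8-dien-3-one | CC(C)=CC[C@H](CCC(=O)C=C(OC)OC)C(C)=C | intermediate
18 | {[(3Z,6R)-1,1-dimethoxy-9-methyl-6-(prop-1-en-2-yl)deca-1,3,8-trien-3-yl]oxy}trimethylsilane | CC(C)=CC[C@H](C/C=C(/C=C(OC)OC)O[Si](C)(C)C)C(C)=C | intermediate
19 | (2S)-2-[4-(tert-butyldimethylsilyloxy)phenyl]-5,5-dimethoxy-8-[(2R)-5-methyl-2-(prop-1-en-2-yl)hex-4-en-1-yl]-4a-(phenylsulfinyl)-7-(trimethylsilyloxy)-2,3,4a,5,8,8a-hexahydro-4H-chromen-4-one, cis-fused, mixture at C4a, C8, C8a and sulfur | C=C(C)[C@H](CC=C(C)C)CC1C(O[Si](C)(C)C)=CC(OC)(OC)C2(S(=O)c3ccccc3)C1O[C@H](c1ccc(O[Si](C)(C)C(C)(C)C)cc1)CC2=O | intermediate (not isolated)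
20 | (2S)-2-[4-(tert-butyldimethylsilyloxy)phenyl]-5,5-dimethoxy-8-[(2R)-5-methyl-2-(prop-1-en-2-yl)hex-4-en-1-yl]-7-(trimethylsilyloxy)-2,3,5,8-tetrahydro-4H-chromen-4-one, mixture at C8 | C=C(C)[C@H](CC=C(C)C)CC1C(O[Si](C)(C)C)=CC(OC)(OC)C2=C1O[C@H](c1ccc(O[Si](C)(C)C(C)(C)C)cc1)CC2=O | intermediate (not isolated)
21 | (2S)-2-[4-(tert-butyldimethylsilyloxy)phenyl]-5-methoxy-8-[(2R)-5-methyl-2-(prop-1-en-2-yl)hex-4-en-1-yl]-7-(trimethylsilyloxy)chroman-4-one | C=C(C)[C@H](CC=C(C)C)Cc1c(O[Si](C)(C)C)cc(OC)c2c1O[C@H](c1ccc(O[Si](C)(C)C(C)(C)C)cc1)CC2=O | intermediate (not isolated)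
22 | (2S)-2-[4-(tert-butyldimethylsilyloxy)phenyl]-7-hydroxy-5-methoxy-8-[(2R)-5-methyl-2-(prop-1-en-2-yl)hex-4-en-1-yl]chroman-4-one | C=C(C)[C@H](CC=C(C)C)Cc1c(O)cc(OC)c2c1O[C@H](c1ccc(O[Si](C)(C)C(C)(C)C)cc1)CC2=O | intermediate
23 | kushenol U, (2S)-7-hydroxy-2-(4-hydroxyphenyl)-5-methoxy-8-[(2R)-5-methyl-2-(prop-1-en-2-yl)hex-4-en-1-yl]chroman-4-one | C=C(C)[C@H](CC=C(C)C)Cc1c(O)cc(OC)c2c1O[C@H](c1ccc(O)cc1)CC2=O | target

**Step count and risks**

Total step count: 12. Longest linear sequence: 8 steps (steps 5 to 12, from (S)-limonene); the pyranone branch (steps 1 to 4) joins at step 11.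

Steps most likely to fail:

1. Step 11. The cycloaddition may stop at the open-chain Michael stage after the first C–C bond, or the diene may be consumed by the sulfenic acid set free before the dienophile is used up. Fallback: the two bonds are made one at a time, setting out from 7 and 18. ZnBr2 in CH2Cl2 at −78 °C, chelating the sulfinyl and carbonyl oxygens of 7, should promote Mukaiyama–Michael addition of the silyl-enol-ether terminus of 18 to C8a and give, after aqueous work-up, the open-chain Michael adduct F1, in which the β,β-dimethoxy enone is intact and C4a–H is the acidic proton of a β-keto sulfoxide. Et3N in MeCN at rt should then close ring A by addition of C4a to the ketene-acetal carbon with loss of methanol, giving the bicyclic vinylogous ester F2. Heating F2 in toluene at 80 °C should eliminate PhSOH, and the dienone formed tautomerises to the phenol, which returns to the route at 22.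

2. Step 8. Hypobromite may brominate or hydroxybrominate the trisubstituted and 1,1-disubstituted alkenes in competition with enolate bromination. Fallback: a halogen-free degradation setting out from 12. LDA in THF at −78 °C forms the kinetic methyl enolate, which is hydroxylated with 2-(phenylsulfonyl)-3-phenyloxaziridine to the α-hydroxy ketone F3. NaIO4 in aqueous THF then cleaves the ketol to the acid and formaldehyde, returning to the route at 14.

3. Step 3. Attack of the sulfenyl chloride on the deactivated enol-ether carbon may be slow, or it may be diverted to C3 through the enol. Fallback: C–S bond formation by cross-coupling, setting out from 5. I2 and pyridine in CH2Cl2 at rt should give the 5-iodopyranone F4 by α-iodination of the vinylogous ester. Coupling of F4 with PhSSnBu3 under Pd(PPh3)4 catalysis in toluene at 100 °C is neutral, with no free thiolate that could add to C6 and open the ring, and returns to the route at 6.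

**Further compounds**

F1 | step 11 | (2S)-2-[4-(tert-butyldimethylsilyloxy)phenyl]-6-[(6R)-1,1-dimethoxy-9-methyl-3-oxo-6-(prop-1-en-2-yl)deca-1,8-dien-4-yl]-5-(phenylsulfinyl)tetrahydro-4H-pyran-4-one | C=C(C)[C@H](CC=C(C)C)CC(C(=O)C=C(OC)OC)C1O[C@H](c2ccc(O[Si](C)(C)C(C)(C)C)cc2)CC(=O)C1S(=O)c1ccccc1
F2 | step 11 | (2S)-2-[4-(tert-butyldimethylsilyloxy)phenyl]-5-methoxy-8-[(2R)-5-methyl-2-(prop-1-en-2-yl)hex-4-en-1-yl]-4a-(phenylsulfinyl)-2,3,4a,8a-tetrahydro-4H-chromene-4,7(8H)-dione | C=C(C)[C@H](CC=C(C)C)CC1C(=O)C=C(OC)C2(S(=O)c3ccccc3)C1O[C@H](c1ccc(O[Si](C)(C)C(C)(C)C)cc1)CC2=O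
F3 | step 8 | (5S)-1-hydroxy-8-methyl-5-(prop-1-en-2-yl)non-7-en-2-one | CC(C)=CC[C@H](CCC(=O)CO)C(C)=C
F4 | step 3 | (2S)-2-[4-(tert-butyldimethylsilyloxy)phenyl]-5-iodo-2,3-dihydro-4H-pyran-4-one | O=C1C(I)=CO[C@H](c2ccc(O[Si](C)(C)C(C)(C)C)cc2)C1
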